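**Plan**

1. Target numbering (2-oxaspiro[4.5]decane): C1 lactone CH–O, C5 spiro carbon, C6 ketone, C7=C8, C9 CH–OAc, C10 CH2. C9 is allylic to the C7=C8 alkene of the enone and is tied to C5 through C10, so the six-membered ring can be cut at C8–C9 into a Z-β-iodoenone and a CH2CHO arm that both hang from C5.
2. Retrosynthetic cuts, in order: acetate C–O; C8–C9 (alkenylchromium plus aldehyde); vinylic C–I; C5–C10 (enolate alkylation); acyl–alkyne C–C; C1–C5 and the lactone C–O (aldol–lactonisation); the CH2–CH= bond of the skipped diene (Stille).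
3. Forward: the side-chain dienal is made first, the γ-lactone ring arises by aldol–lactonisation, the quaternary carbon is alkylated, the aldehyde and the Z-iodoenone are unveiled, the cyclohexenone ring closes last, and acetylation finishes the route.
4. Stereochemistry: C1 (R) from an Evans syn aldol under control of (4S)-4-benzyloxazolidin-2-one; C5 (R) from alkylation anti to the C1 side chain; C9 (S) in the ring closure; the E alkenes from syn hydrostannation and an E bromo ester; the Z iodoalkene from anti hydroiodination.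
5. Monocyclic lactones are numbered as oxolan-2-ones: their C4 becomes the spiro carbon and their C5 becomes C1.

Key step: step 16

Remark (assumption): commercial 4 is enriched in the 2E isomer and is taken here as the pure 2E ester after fractional distillation.

**Step 1**
Reactants: 1 2-methylbut-3-yn-2-ol
Product: 2 triethyl[(2-methylbut-3-yn-2-yl)oxy]silane
Conditions: Et3SiOTf, 2,6-lutidine, CH2Cl2, 0 °C
Reagents that add atoms: triethylsilyl triflate, CC[Si](CC)(CC)OS(=O)(=O)C(F)(F)F
Why: Silylation of a tertiary alcohol with a silyl triflate and a hindered pyridine base is routine, and the triethylsilyl ether masks the one hydroxyl that would interfere with the boron enolate, the acid chloride and the enolate alkylation later on.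

**Step 2**
Reactants: 2 triethyl[(2-methylbut-3-yn-2-yl)oxy]silane
Product: 3 triethyl{[(3E)-2-methyl-4-(tributylstannyl)but-3-en-2-yl]oxy}silane
Conditions: Bu3SnH, PdCl2(PPh3)2 (2 mol%), THF, 0 °C to rt
Reagents that add atoms: tributyltin hydride, CCCC[SnH](CCCC)CCCC
Why: Palladium-catalysed hydrostannation adds H and Sn syn across the terminal alkyne, and the fully substituted propargylic carbon should steer tin to the terminal carbon, giving the E-alkenylstannane.

**Step 3**
Reactants: 3 the E-alkenylstannane; 4 ethyl (2E)-4-bromo-3-methylbut-2-enoate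
Product: 5 ethyl (2E,5E)-3,7-dimethyl-7-(triethylsilyloxy)octa-2,5-dienoate
Conditions: Pd2(dba)3 (2.5 mol%), AsPh3 (10 mol%), NMP, rt to 40 °C
Reagents that add atoms: none
Why: Stille coupling of an allylic bromide with an alkenylstannane joins the sp3 and sp2 carbons at the unsubstituted allyl terminus with retention of the stannane geometry and without base, so the skipped diene should not drift into conjugation.

**Step 4**
Reactants: 5 the dienoate
Product: 6 (2E,5E)-3,7-dimethyl-7-(triethylsilyloxy)octa-2,5-dien-1-ol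
Conditions: i-Bu2AlH (2.2 equiv), CH2Cl2, −78 °C; aqueous potassium sodium tartrate
Reagents that add atoms: none
Why: 1,2-Reduction of an enoate to the allylic alcohol with i-Bu2AlH at low temperature is standard and leaves the silyl ether and both alkenes untouched.

**Step 5**
Reactants: 6 the dienol
Product: 7 (2E,5E)-3,7-dimethyl-7-(triethylsilyloxy)octa-2,5-dienal
Conditions: MnO2 (activated, excess), CH2Cl2, rt
Reagents that add atoms: none
Why: Allylic oxidation with MnO2 is selective for the primary allylic alcohol and is neutral, so the 2E geometry and the skipped diene should be retained.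

**Step 6**
Reactants: 8 methyl 4-chloro-4-oxobutanoate; 9 (4S)-4-benzyl-1,3-oxazolidin-2-one
Product: 10 methyl 4-[(4S)-4-benzyl-2-oxo-1,3-oxazolidin-3-yl]-4-oxobutanoate
Conditions: Et3N, DMAP (cat.), CH2Cl2, 0 °C to rt
Reagents that add atoms: none
Why: N-Acylation of an oxazolidinone by an acid chloride under amine and DMAP catalysis is a standard way to attach the auxiliary.

**Step 7**
Reactants: 10 the succinate imide; 7 the dienal
Product: 13 (4S)-4-benzyl-3-{(2R,3S)-2-[(1E,4E)-2,6-dimethyl-6-(triethylsilyloxy)hepta-1,4-dien-1-yl]-5-oxooxolane-3-carbonyl}-1,3-oxazolidin-2-one, via dibutylboron Z-enolate 11 (not isolated), via open-chain syn-aldol ester 12 (not isolated)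
Conditions: Bu2BOTf, i-Pr2NEt, CH2Cl2, 0 °C; 7, −78 to 0 °C; aq. NaH2PO4/Na2HPO4 (pH 7), MeOH, H2O2, 0 °C; then PPTS (cat.), CH2Cl2, rt
Reagents that add atoms: none
Why: In this Evans syn aldol the Z-boron enolate reacts through a closed chair transition state with one face shielded by the benzyl group of the (S)-auxiliary, which should give the (3S,4R) syn adduct; its hydroxyl then closes onto the methyl ester (5-exo-trig lactonisation), so the lactone C5 is set as R with the acyl group trans to the side chain.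

**Step 8**
Reactants: 13 the lactone imide
Product: 15 (2R,3S)-2-[(1E,4E)-2,6-dimethyl-6-(triethylsilyloxy)hepta-1,4-dien-1-yl]-5-oxooxolane-3-carboxylic acid, via peroxy acid 14 (not isolated)
Conditions: LiOH, H2O2, THF/H2O, 0 °C; Na2SO3; 1 M HCl to pH 3
Reagents that add atoms: hydrogen peroxide, OO
Why: Hydroperoxide cleavage of an N-acyloxazolidinone attacks the exocyclic imide carbonyl selectively and returns the auxiliary, and any lactone opened by hydroxide should reclose on acidification because only the CH2CO2H arm can form a five-membered ring with the carbinol.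

**Step 9**
Reactants: 15 the lactone acid; 16 ethynyltrimethylsilane
Product: 18 (4S,5R)-5-[(1E,4E)-2,6-dimethyl-6-(triethylsilyloxy)hepta-1,4-dien-1-yl]-4-[3-(trimethylsilyl)prop-2-ynoyl]oxolan-2-one, via acid chloride 17 (not isolated)
Conditions: 1-chloro-N,N,2-trimethylprop-1-en-1-amine, CH2Cl2, 0 °C; then 16, PdCl2(PPh3)2 (2 mol%), CuI (4 mol%), Et3N, THF, rt
Reagents that add atoms: none
Why: The α-chloroenamine forms the acid chloride without releasing HCl, and the acyl Sonogashira coupling is a standard ynone synthesis in which the acid chloride should take up zerovalent palladium far faster than the hindered allylic lactone; C4 may equilibrate under Et3N but is planarised in step 11 anyway.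

**Step 10**
Reactants: 19 2-[(tert-butyldimethylsilyl)oxy]ethan-1-ol
Product: 20 2-[(tert-butyldimethylsilyl)oxy]ethyl trifluoromethanesulfonate
Conditions: Tf2O, 2,6-lutidine, CH2Cl2, −78 °C; used at once
Reagents that add atoms: triflic anhydride, O=S(=O)(OS(=O)(=O)C(F)(F)F)C(F)(F)F
Why: Sulfonylation of a primary alcohol with triflic anhydride and a hindered base gives the triflate cleanly, an electrophile reactive enough to build a quaternary carbon where the corresponding iodide would be too slow.

**Step 11**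
Reactants: 18 the ynone lactone; 20 the silyloxyethyl triflate
Product: 22 (4R,5R)-4-{2-[(tert-butyldimethylsilyl)oxy]ethyl}-5-[(1E,4E)-2,6-dimethyl-6-(triethylsilyloxy)hepta-1,4-dien-1-yl]-4-[3-(trimethylsilyl)prop-2-ynoyl]oxolan-2-one, via lithium enolate 21 (not isolated)
Conditions: LiN(SiMe3)2, THF, −78 °C; then 20, −78 to −30 °C
Reagents that add atoms: none
Why: In this ketone enolate C-alkylation the C4–H next to the ynone is by far the most acidic site, the lactone C–O bond lies near the plane of the ring-bound enolate carbon and is therefore badly aligned for β-elimination, and the triflate should approach planar C4 anti to the C5 dienyl group, placing the new arm trans to the side chain and setting C4 as R.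

**Step 12**
Reactants: 22 the alkylated lactone
Product: 23 (4R,5R)-4-(2-hydroxyethyl)-5-[(1E,4E)-6-hydroxy-2,6-dimethylhepta-1,4-dien-1-yl]-4-[3-(trimethylsilyl)prop-2-ynoyl]oxolan-2-one
Conditions: 48% aq. HF, MeCN, 0 °C to rt
Reagents that add atoms: none
Why: Acidic fluoride cleaves the primary tert-butyldimethylsilyl and the tertiary triethylsilyl ether at Si–O, whereas the alkynyl C–Si bond needs a basic nucleophile and should stay, so the ynone remains capped while a free primary alcohol is present.

**Step 13**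
Reactants: 23 the diol
Product: 24 2-{(2R,3R)-2-[(1E,4E)-6-hydroxy-2,6-dimethylhepta-1,4-dien-1-yl]-5-oxo-3-[3-(trimethylsilyl)prop-2-ynoyl]oxolan-3-yl}acetaldehyde
Conditions: Dess–Martin periodinane, CH2Cl2, 0 °C to rt
Reagents that add atoms: none
Why: Dess–Martin oxidation takes the primary alcohol to the aldehyde (through the open form if it rests as the five-membered hemiketal on the ketone) and cannot oxidise the tertiary alcohol.

**Step 14**
Reactants: 24 the silylated ynone aldehyde
Product: 25 2-{(2R,3R)-2-[(1E,4E)-6-hydroxy-2,6-dimethylhepta-1,4-dien-1-yl]-5-oxo-3-(prop-2-ynoyl)oxolan-3-yl}acetaldehyde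
Conditions: Bu4NF, AcOH (1:1), THF, −78 °C
Reagents that add atoms: none
Why: Buffered fluoride C-desilylation of an ynone is fast at low temperature, and acetic acid protonates the acetylide at once, so neither the enolisable aldehyde nor the terminal ynone meets free base.

**Step 15**
Reactants: 25 the terminal ynone aldehyde
Product: 26 2-{(2R,3R)-2-[(1E,4E)-6-hydroxy-2,6-dimethylhepta-1,4-dien-1-yl]-3-[(2Z)-3-iodoprop-2-enoyl]-5-oxooxolan-3-yl}acetaldehyde
Conditions: NaI, AcOH, rt
Reagents that add atoms: sodium iodide, [Na+].[I-]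
Why: In this conjugate hydroiodination iodide adds to the β-carbon of the terminal ynone and the allenolate is protonated on the side away from iodine, a net anti addition that should give the Z-β-iodoenone under kinetic control while the aldehyde, the lactone and the tertiary alcohol tolerate acetic acid at room temperature.

**Step 16**
Reactants: 26 the Z-iodoenone aldehyde
Product: 28 (1R,5R,9S)-9-hydroxy-1-[(1E,4E)-6-hydroxy-2,6-dimethylhepta-1,4-dien-1-yl]-2-oxaspiro[4.5]dec-7-ene-3,6-dione, via alkenylchromium dichloride 27 (not isolated)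
Conditions: CrCl2 (6 equiv), NiCl2 (2 mol%), degassed DMSO, 0.005 M, rt; aqueous work-up
Reagents that add atoms: none
Why: Zerovalent nickel, formed from NiCl2 by divalent chromium, inserts into the vinylic C–I bond and hands the alkenyl group to trivalent chromium with retention of the Z geometry, and the alkenylchromium 27 then adds to the aldehyde held on the same quaternary carbon. The closest known reaction is the intramolecular Nozaki–Hiyama–Kishi cyclisation of iodoalkenes onto aldehydes to give cyclic allylic alcohols. The cyclohexenone ring closes in a 6-exo-trig mode, the C8–C9 bond and the C9 carbinol forming together. The C9 configuration is controlled by the spiro carbon: in the half-chair closure the chromium-bound oxygen should sit pseudo-equatorial and the ring should fold so that the branched lactone carbon C1, not the lactone CH2, takes the other equatorial site, which places the oxygen cis to C1 (9S). The step needs addition to the aldehyde in preference to the ketone and the lactone, which organochromium reagents provide, and it needs the two ends within reach, which the Z alkene and the shared quaternary carbon secure; the free tertiary alcohol is tolerated.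

**Step 17**
Reactants: 28 the hydroxy enone
Product: 29 (+)-miliusane XVII, the C9 acetate of 28
Conditions: Ac2O, pyridine, CH2Cl2, 0 °C to rt
Reagents that add atoms: acetic anhydride, CC(=O)OC(C)=O
Why: Acylation with acetic anhydride and pyridine, without a stronger acyl-transfer catalyst, should esterify the secondary allylic alcohol and leave the hindered tertiary alcohol free.

**Compound list**

1 | 2-methylbut-3-yn-2-ol | CC(C)(O)C#C | starting material
2 | triethyl[(2-methylbut-3-yn-2-yl)oxy]silane | CC[Si](CC)(CC)OC(C)(C)C#C | intermediate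
3 | triethyl{[(3E)-2-methyl-4-(tributylstannyl)but-3-en-2-yl]oxy}silane | CCCC[Sn](CCCC)(CCCC)/C=C/C(C)(C)O[Si](CC)(CC)CC | intermediate
4 | ethyl (2E)-4-bromo-3-methylbut-2-enoate | CCOC(=O)/C=C(\C)CBr | starting material
5 | ethyl (2E,5E)-3,7-dimethyl-7-(triethylsilyloxy)octa-2,5-dienoate | CCOC(=O)/C=C(\C)C/C=C/C(C)(C)O[Si](CC)(CC)CC | intermediate
6 | (2E,5E)-3,7-dimethyl-7-(triethylsilyloxy)octa-2,5-dien-1-ol | OC/C=C(\C)C/C=C/C(C)(C)O[Si](CC)(CC)CC | intermediate
7 | (2E,5E)-3,7-dimethyl-7-(triethylsilyloxy)octa-2,5-dienal | O=C/C=C(\C)C/C=C/C(C)(C)O[Si](CC)(CC)CC | intermediate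
8 | methyl 4-chloro-4-oxobutanoate | COC(=O)CCC(Cl)=O | starting material
9 | (4S)-4-benzyl-1,3-oxazolidin-2-one | O=C1N[C@@H](Cc2ccccc2)CO1 | starting material
10 | methyl 4-[(4S)-4-benzyl-2-oxo-1,3-oxazolidin-3-yl]-4-oxobutanoate | COC(=O)CCC(=O)N1[C@@H](Cc2ccccc2)COC1=O | intermediate
11 | dibutylboron Z-enolate of 10 (not isolated) | CCCCB(CCCC)O/C(=C\CC(=O)OC)N1[C@@H](Cc2ccccc2)COC1=O | intermediate
12 | methyl (3S,4R,5E,8E)-3-{[(4S)-4-benzyl-2-oxo-1,3-oxazolidin-3-yl]carbonyl}-4-hydroxy-6,10-dimethyl-10-(triethylsilyloxy)undeca-5,8-dienoate (not isolated) | COC(=O)C[C@H](C(=O)N1[C@@H](Cc2ccccc2)COC1=O)[C@H](O)/C=C(\C)C/C=C/C(C)(C)O[Si](CC)(CC)CC | intermediate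
13 | (4S)-4-benzyl-3-{(2R,3S)-2-[(1E,4E)-2,6-dimethyl-6-(triethylsilyloxy)hepta-1,4-dien-1-yl]-5-oxooxolane-3-carbonyl}-1,3-oxazolidin-2-one (trans lactone) | O=C1C[C@H](C(=O)N2[C@@H](Cc3ccccc3)COC2=O)[C@@H](/C=C(\C)C/C=C/C(C)(C)O[Si](CC)(CC)CC)O1 | intermediate
14 | (2R,3S)-2-[(1E,4E)-2,6-dimethyl-6-(triethylsilyloxy)hepta-1,4-dien-1-yl]-5-oxooxolane-3-carboperoxoic acid (not isolated) | O=C1C[C@H](C(=O)OO)[C@@H](/C=C(\C)C/C=C/C(C)(C)O[Si](CC)(CC)CC)O1 | intermediate
15 | (2R,3S)-2-[(1E,4E)-2,6-dimethyl-6-(triethylsilyloxy)hepta-1,4-dien-1-yl]-5-oxooxolane-3-carboxylic acid | O=C1C[C@H](C(=O)O)[C@@H](/C=C(\C)C/C=C/C(C)(C)O[Si](CC)(CC)CC)O1 | intermediate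
16 | ethynyltrimethylsilane | C[Si](C)(C)C#C | starting material
17 | (2R,3S)-2-[(1E,4E)-2,6-dimethyl-6-(triethylsilyloxy)hepta-1,4-dien-1-yl]-5-oxooxolane-3-carbonyl chloride (not isolated) | O=C1C[C@H](C(Cl)=O)[C@@H](/C=C(\C)C/C=C/C(C)(C)O[Si](CC)(CC)CC)O1 | intermediate
18 | (4S,5R)-5-[(1E,4E)-2,6-dimethyl-6-(triethylsilyloxy)hepta-1,4-dien-1-yl]-4-[3-(trimethylsilyl)prop-2-ynoyl]oxolan-2-one | O=C1C[C@H](C(=O)C#C[Si](C)(C)C)[C@@H](/C=C(\C)C/C=C/C(C)(C)O[Si](CC)(CC)CC)O1 | intermediate
19 | 2-[(tert-butyldimethylsilyl)oxy]ethan-1-ol | CC(C)(C)[Si](C)(C)OCCO | starting material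
20 | 2-[(tert-butyldimethylsilyl)oxy]ethyl trifluoromethanesulfonate | CC(C)(C)[Si](C)(C)OCCOS(=O)(=O)C(F)(F)F | intermediate
21 | lithium enolate of 18 at C4 (enolate geometry immaterial; not isolated) | [Li]OC(C#C[Si](C)(C)C)=C1CC(=O)O[C@@H]1/C=C(\C)C/C=C/C(C)(C)O[Si](CC)(CC)CC | intermediate
22 | (4R,5R)-4-{2-[(tert-butyldimethylsilyl)oxy]ethyl}-5-[(1E,4E)-2,6-dimethyl-6-(triethylsilyloxy)hepta-1,4-dien-1-yl]-4-[3-(trimethylsilyl)prop-2-ynoyl]oxolan-2-one | CC(C)(C)[Si](C)(C)OCC[C@]1(CC(=O)O[C@@H]1/C=C(\C)C/C=C/C(C)(C)O[Si](CC)(CC)CC)C(=O)C#C[Si](C)(C)C | intermediate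
23 | (4R,5R)-4-(2-hydroxyethyl)-5-[(1E,4E)-6-hydroxy-2,6-dimethylhepta-1,4-dien-1-yl]-4-[3-(trimethylsilyl)prop-2-ynoyl]oxolan-2-one | OCC[C@]1(CC(=O)O[C@@H]1/C=C(\C)C/C=C/C(C)(C)O)C(=O)C#C[Si](C)(C)C | intermediate
24 | 2-{(2R,3R)-2-[(1E,4E)-6-hydroxy-2,6-dimethylhepta-1,4-dien-1-yl]-5-oxo-3-[3-(trimethylsilyl)prop-2-ynoyl]oxolan-3-yl}acetaldehyde | O=CC[C@]1(CC(=O)O[C@@H]1/C=C(\C)C/C=C/C(C)(C)O)C(=O)C#C[Si](C)(C)C | intermediate
25 | 2-{(2R,3R)-2-[(1E,4E)-6-hydroxy-2,6-dimethylhepta-1,4-dien-1-yl]-5-oxo-3-(prop-2-ynoyl)oxolan-3-yl}acetaldehyde | O=CC[C@]1(CC(=O)O[C@@H]1/C=C(\C)C/C=C/C(C)(C)O)C(=O)C#C | intermediate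
26 | 2-{(2R,3R)-2-[(1E,4E)-6-hydroxy-2,6-dimethylhepta-1,4-dien-1-yl]-3-[(2Z)-3-iodoprop-2-enoyl]-5-oxooxolan-3-yl}acetaldehyde | O=CC[C@]1(CC(=O)O[C@@H]1/C=C(\C)C/C=C/C(C)(C)O)C(=O)/C=C\I | intermediate
27 | Z-alkenylchromium dichloride from 26, trivalent chromium on the former iodine-bearing carbon (not isolated) | O=CC[C@]1(CC(=O)O[C@@H]1/C=C(\C)C/C=C/C(C)(C)O)C(=O)/C=C\[Cr](Cl)Cl | intermediate
28 | (1R,5R,9S)-9-hydroxy-1-[(1E,4E)-6-hydroxy-2,6-dimethylhepta-1,4-dien-1-yl]-2-oxaspiro[4.5]dec-7-ene-3,6-dione | O[C@@H]1C=CC(=O)[C@@]2(CC(=O)O[C@@H]2/C=C(\C)C/C=C/C(C)(C)O)C1 | intermediate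
29 | (+)-miliusane XVII; (1R,5R,9S)-1-[(1E,4E)-6-hydroxy-2,6-dimethylhepta-1,4-dien-1-yl]-3,6-dioxo-2-oxaspiro[4.5]dec-7-en-9-yl acetate (numbered as 28) | CC(=O)O[C@@H]1C=CC(=O)[C@@]2(CC(=O)O[C@@H]2/C=C(\C)C/C=C/C(C)(C)O)C1 | target

**Step count and risks**

Total steps: 17. Longest linear sequence: 15 (steps 1–5, 7–9, 11–17); steps 6 and 10 are side branches.

Steps most likely to fail:

Step 11. The delocalised enolate may be alkylated on oxygen by the hard triflate, or base may open the lactone by β-elimination, instead of forming the C–C bond. The fallback sets out from 18. Its lithium enolate (LiN(SiMe3)2, THF, −78 °C) would be added in a conjugate sense to 1-(methylsulfinyl)-1-(methylsulfanyl)ethene, a soft two-carbon acceptor at the aldehyde oxidation level that cannot O-alkylate. Addition anti to the side chain should give (4S,5R)-5-[(1E,4E)-2,6-dimethyl-6-(triethylsilyloxy)hepta-1,4-dien-1-yl]-4-[2-(methanesulfinyl)-2-(methylsulfanyl)ethyl]-4-[3-(trimethylsilyl)prop-2-ynoyl]oxolan-2-one F1, with the same spatial arrangement at C4 as in 22; the descriptor changes only through the sulfur substituents. Dilute aqueous HCl in THF at 0 °C would then hydrolyse the dithioacetal S-oxide to the aldehyde and remove the triethylsilyl ether in the same operation. The fallback comes back to the route at 24, before step 14.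

Step 16. Facial selectivity at C9 in the ring closure may be poor, since it rests only on a conformational preference of the half-chair. The fallback sets out from 28 as its mixture with the C9 epimer. Dess–Martin periodinane would oxidise both epimers to (1R,5R)-1-[(1E,4E)-6-hydroxy-2,6-dimethylhepta-1,4-dien-1-yl]-2-oxaspiro[4.5]dec-7-ene-3,6,9-trione F2. A Corey–Bakshi–Shibata reduction with (R)-2-methyl-CBS-oxazaborolidine and catecholborane in toluene at −78 °C would then reduce the C9 ketone under reagent control; the C6 ketone is shielded by the spiro carbon. The fallback comes back to the route at 28 as a single epimer.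

Step 15. With the tertiary allylic alcohol and the aldehyde unprotected, acid-promoted ionisation of the alcohol or Z-to-E drift of the iodoenone may erode the material right before the key step. The fallback sets out from 22 and moves the hydroiodination ahead of the deprotection. Bu4NF/AcOH at −78 °C would give (4R,5R)-4-{2-[(tert-butyldimethylsilyl)oxy]ethyl}-5-[(1E,4E)-2,6-dimethyl-6-(triethylsilyloxy)hepta-1,4-dien-1-yl]-4-(prop-2-ynoyl)oxolan-2-one F3. NaI/AcOH would give the corresponding 4-[(2Z)-3-iodoprop-2-enoyl] lactone F4 with both silyl ethers in place. Aqueous HF in MeCN would free (4R,5R)-4-(2-hydroxyethyl)-5-[(1E,4E)-6-hydroxy-2,6-dimethylhepta-1,4-dien-1-yl]-4-[(2Z)-3-iodoprop-2-enoyl]oxolan-2-one F5. Dess–Martin oxidation of its primary alcohol comes back to the route at 26.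

**Further compounds**

F1 | step 11 | (4S,5R)-5-[(1E,4E)-2,6-dimethyl-6-(triethylsilyloxy)hepta-1,4-dien-1-yl]-4-[2-(methanesulfinyl)-2-(methylsulfanyl)ethyl]-4-[3-(trimethylsilyl)prop-2-ynoyl]oxolan-2-one (mixture at sulfur and at the dithioacetal carbon) | CS(=O)C(SC)C[C@]1(CC(=O)O[C@@H]1/C=C(\C)C/C=C/C(C)(C)O[Si](CC)(CC)CC)C(=O)C#C[Si](C)(C)C
F2 | step 16 | (1R,5R)-1-[(1E,4E)-6-hydroxy-2,6-dimethylhepta-1,4-dien-1-yl]-2-oxaspiro[4.5]dec-7-ene-3,6,9-trione | O=C1C=CC(=O)[C@@]2(CC(=O)O[C@@H]2/C=C(\C)C/C=C/C(C)(C)O)C1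
F3 | step 15 | (4R,5R)-4-{2-[(tert-butyldimethylsilyl)oxy]ethyl}-5-[(1E,4E)-2,6-dimethyl-6-(triethylsilyloxy)hepta-1,4-dien-1-yl]-4-(prop-2-ynoyl)oxolan-2-one | CC(C)(C)[Si](C)(C)OCC[C@]1(CC(=O)O[C@@H]1/C=C(\C)C/C=C/C(C)(C)O[Si](CC)(CC)CC)C(=O)C#C
F4 | step 15 | (4R,5R)-4-{2-[(tert-butyldimethylsilyl)oxy]ethyl}-5-[(1E,4E)-2,6-dimethyl-6-(triethylsilyloxy)hepta-1,4-dien-1-yl]-4-[(2Z)-3-iodoprop-2-enoyl]oxolan-2-one | CC(C)(C)[Si](C)(C)OCC[C@]1(CC(=O)O[C@@H]1/C=C(\C)C/C=C/C(C)(C)O[Si](CC)(CC)CC)C(=O)/C=C\I
F5 | step 15 | (4R,5R)-4-(2-hydroxyethyl)-5-[(1E,4E)-6-hydroxy-2,6-dimethylhepta-1,4-dien-1-yl]-4-[(2Z)-3-iodoprop-2-enoyl]oxolan-2-one | OCC[C@]1(CC(=O)O[C@@H]1/C=C(\C)C/C=C/C(C)(C)O)C(=O)/C=C\I
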